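The synthesis rests on disconnecting the diarylmethane at the bond between the benzylic CH2 and C4 of ring B (the 3,5-dibromo-4-hydroxyphenyl ring). The CH2 sits ortho to the phenolic oxygen of ring A (the ring bearing the hydroxymethyl group), so it can be unmasked from a salicyl alcohol as an ortho-quinone methide, a dearomatised ring A. Ring B is 2,6-dibromophenol, whose two ortho positions carry bromine, so only the para carbon can attack. One operation thus forms the C–C bond and rearomatises ring A with the full substitution pattern in place. The future hydroxymethyl group of ring A is carried as a methyl ester, inert to ionisation, and is reduced last.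

Key step: step 3

Remark: the target has no stereocentre, so no stereocontrol is needed anywhere in the route.

Step 1
Reactants: 1 methyl 3-formyl-4-hydroxybenzoate
Product: 2 methyl 3-bromo-5-formyl-4-hydroxybenzoate
Conditions: NBS (1.05 equiv), DMF, 0 °C to rt
Reagents that add atoms: N-bromosuccinimide, O=C1CCC(=O)N1Br
Why: Electrophilic aromatic bromination; the hydroxyl group directs to its one open ortho position, and the formyl and ester groups are both meta-directing to that same carbon, so a single monobromide should form.

Step 2
Reactants: 2 methyl 3-bromo-5-formyl-4-hydroxybenzoate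
Product: 3 methyl 3-bromo-4-hydroxy-5-(hydroxymethyl)benzoate
Conditions: NaBH4 (1 equiv), MeOH/THF, 0 °C; sat. aq. NH4Cl
Reagents that add atoms: none
Why: Chemoselective borohydride reduction; NaBH4 at 0 °C should reduce the aldehyde to the salicyl alcohol and leave the methyl ester and the aryl bromide untouched.

Step 3
Reactants: 3 methyl 3-bromo-4-hydroxy-5-(hydroxymethyl)benzoate; 4 2,6-dibromophenol
Product: 6 methyl 3-bromo-5-(3,5-dibromo-4-hydroxybenzyl)-4-hydroxybenzoate, via ortho-quinone methide 5 (not isolated)
Conditions: 4 (3 equiv), TfOH (10 mol%), (CF3)2CHOH, 40 °C
Reagents that add atoms: none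
Why: The strong acid in the ionising, weakly nucleophilic solvent protonates the benzylic hydroxyl of 3, and water leaves with the push of the ortho phenolic oxygen to give the ortho-quinone methide 5 (or its O-protonated form); C4 of 4 then adds in a conjugate sense to the exocyclic methylene, which restores the aromaticity of ring A, and loss of a proton rearomatises ring B. The closest known reaction type is the acid-catalysed Friedel-Crafts benzylation of phenols by salicyl alcohols through ortho-quinone methides, as in phenol-formaldehyde condensation. No ring is closed and no stereocentre is formed. The selectivity needed is C-alkylation at the para carbon of 4 only; the two ortho bromine atoms secure it by blocking both ortho positions, and O-alkylation is reversible under acid and should drain to the diarylmethane. Self-condensation of 3 and over-alkylation of 6 are excluded because every position ortho or para to a hydroxyl in ring A and in the product is already substituted, and the ester, unlike a para-hydroxymethyl group, cannot ionise to a para-quinone methide.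

Step 4
Reactants: 6 methyl 3-bromo-5-(3,5-dibromo-4-hydroxybenzyl)-4-hydroxybenzoate
Product: 7 thelephenol, 2-bromo-6-(3,5-dibromo-4-hydroxybenzyl)-4-(hydroxymethyl)phenol
Conditions: iBu2AlH (6 equiv), THF, −78 °C to 0 °C; aq. potassium sodium tartrate (KNaC4H4O6)
Reagents that add atoms: none
Why: Ester reduction with an aluminium hydride; two equivalents of iBu2AlH are consumed by the phenols and the rest should reduce the ester through the aldehyde to the primary alcohol, the aryl bromides are inert, and the neutral tartrate work-up avoids acid that would ionise the para-hydroxybenzyl alcohol.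

Compound list
1 | methyl 3-formyl-4-hydroxybenzoate | COC(=O)c1ccc(O)c(C=O)c1 | starting material
2 | methyl 3-bromo-5-formyl-4-hydroxybenzoate | COC(=O)c1cc(Br)c(O)c(C=O)c1 | intermediate
3 | methyl 3-bromo-4-hydroxy-5-(hydroxymethyl)benzoate | COC(=O)c1cc(Br)c(O)c(CO)c1 | intermediate
4 | 2,6-dibromophenol | Oc1c(Br)cccc1Br | starting material
5 | ortho-quinone methide, methyl 5-bromo-3-methylidene-4-oxocyclohexa-1,5-diene-1-carboxylate (not isolated) | COC(=O)C1=CC(=C)C(=O)C(Br)=C1 | intermediate
6 | methyl 3-bromo-5-(3,5-dibromo-4-hydroxybenzyl)-4-hydroxybenzoate | COC(=O)c1cc(Br)c(O)c(Cc2cc(Br)c(O)c(Br)c2)c1 | intermediate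
7 | thelephenol, 2-bromo-6-(3,5-dibromo-4-hydroxybenzyl)-4-(hydroxymethyl)phenol | OCc1cc(Br)c(O)c(Cc2cc(Br)c(O)c(Br)c2)c1 | target

Total step count: 4
Longest linear sequence: 4 steps (1 to 2 to 3 to 6 to 7); compound 4 is used as purchased.

Steps most likely to fail

Step 3 (key step). The ester and the bromine make the salicyl alcohol slow to ionise, and the doubly brominated phenol is a weak nucleophile. Reversible ether formation could therefore stall the reaction, or forcing acid conditions could bring on migration of bromine. Fallback: from 3, the same ortho-quinone methide is captured with phenol itself (large excess, same acid system), a far better nucleophile. After removal of the ortho-linked isomer this should give methyl 3-bromo-4-hydroxy-5-(4-hydroxybenzyl)benzoate F1. NBS (2.1 equiv) in MeCN at 0 °C should then brominate the two positions ortho to the hydroxyl of ring B, the only activated open positions in the molecule, and the route comes back at 6.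

Step 4. The aluminium phenoxide para to the ester may slow the reduction. Once formed, the para-hydroxybenzyl alkoxide may ionise to a para-quinone methide, which would lead to hydrogenolysis to the methyl compound or to oligomerisation on work-up. Fallback: from 6, both phenols are silylated (TBSOTf, 2,6-lutidine, CH2Cl2, 0 °C) to give methyl 3-bromo-4-(tert-butyldimethylsilyloxy)-5-[3,5-dibromo-4-(tert-butyldimethylsilyloxy)benzyl]benzoate F2. The ester is then reduced with iBu2AlH (2.5 equiv, CH2Cl2, −78 °C) to {3-bromo-4-(tert-butyldimethylsilyloxy)-5-[3,5-dibromo-4-(tert-butyldimethylsilyloxy)benzyl]phenyl}methanol F3. The silyl groups are removed with Bu4NF buffered with AcOH in THF at 0 °C, and the route comes back at 7.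

Step 1. Electrophilic substitution of a phenol that carries two electron-withdrawing groups may be sluggish or incomplete, and the formyl group may be oxidised by the brominating agent. Fallback: from 1, the order is inverted. NaBH4 in MeOH at 0 °C first reduces the aldehyde to methyl 4-hydroxy-3-(hydroxymethyl)benzoate F4, whose ring no longer carries the deactivating formyl group. NBS in MeCN at 0 °C then brominates the one open position ortho to the hydroxyl, and the route comes back at 3.

Further compounds
F1 | step 3 | methyl 3-bromo-4-hydroxy-5-(4-hydroxybenzyl)benzoate | COC(=O)c1cc(Br)c(O)c(Cc2ccc(O)cc2)c1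
F2 | step 4 | methyl 3-bromo-4-(tert-butyldimethylsilyloxy)-5-[3,5-dibromo-4-(tert-butyldimethylsilyloxy)benzyl]benzoate | COC(=O)c1cc(Br)c(O[Si](C)(C)C(C)(C)C)c(Cc2cc(Br)c(O[Si](C)(C)C(C)(C)C)c(Br)c2)c1
F3 | step 4 | {3-bromo-4-(tert-butyldimethylsilyloxy)-5-[3,5-dibromo-4-(tert-butyldimethylsilyloxy)benzyl]phenyl}methanol | OCc1cc(Br)c(O[Si](C)(C)C(C)(C)C)c(Cc2cc(Br)c(O[Si](C)(C)C(C)(C)C)c(Br)c2)c1
F4 | step 1 | methyl 4-hydroxy-3-(hydroxymethyl)benzoate | COC(=O)c1ccc(O)c(CO)c1
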